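**Plan**

1. Cuts: the two ester C–O bonds; the pyran C–O bond at the cyclohexane carbon that bears O and CH3 (back to an exocyclic C=CH2 and the side-chain tertiary alcohol); the bond from the ring-fusion CH to the first CH2 of the pyran arm; and, inside the cyclohexane, the two ring bonds of that same CH, which is thereby a carbon inserted into a cyclopentanone.
2. Enabling feature: in the carbocycle the ring-fusion CH lies between the O-bearing carbon (a latent C=O) and the quaternary C(CH3)(CH2CO2H). Inserting one carbon between C=O and the quaternary α-carbon of a 2,2,3-trisubstituted cyclopentanone creates exactly this array and leaves an enolate located on the inserted carbon alone.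
3. Forward order: cyclopentanone from 2-methylcyclopentenone (conjugate addition, enolate alkylation); one-carbon ring enlargement to the six-membered enolate, joined in the same flask to a C6 iodide made from (R)-linalool; methylenation; closure of the pyran as the second ring; saponification.
4. Stereochemistry: the CH bearing C(CH3)2CO2H by catalytic asymmetric Mukaiyama–Michael addition; the quaternary carbon by alkylation anti to it; the ring-fusion CH by axial alkylation anti to the angular methyl; the O-bearing ring carbon by cis ring closure from that axial arm; the vinyl-bearing carbon bought as (R)-linalool.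

Key step: step 6

Remark on the chemistry: (R)-(−)-linalool of high enantiomeric purity and ketene acetal 2 are taken as commercial; in step 1 the catalyst antipode is the one that gives the (1R) adduct.

**Step 1**
Reactants: 1 2-methylcyclopent-2-en-1-one; 2 1-methoxy-2-methyl-1-(trimethylsilyloxy)prop-1-ene
Product: 3 methyl 2-methyl-2-[(1R)-2-methyl-3-(trimethylsilyloxy)cyclopent-2-en-1-yl]propanoate
Conditions: chiral o-tolyl-oxazaborolidinium triflimide from α,α-diphenylprolinol (10 mol %), toluene, −40 °C; non-aqueous work-up (Et3N, pentane, filtration)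
Reagents that add atoms: none
Why: Catalytic asymmetric Mukaiyama–Michael addition, in which the chiral Lewis acid activates the enone and shields one face of the β-carbon, so the ketene acetal should add 1,4 to set the (R) centre while silyl transfer gives the regiodefined tetrasubstituted enol silane.

**Step 2**
Reactants: 3 methyl 2-methyl-2-[(1R)-2-methyl-3-(trimethylsilyloxy)cyclopent-2-en-1-yl]propanoate
Product: 4 methyl 2-[(1R,2S)-2-(2-methoxy-2-oxoethyl)-2-methyl-3-oxocyclopentyl]-2-methylpropanoate
Conditions: BnMe3N+F− (anhydrous), BrCH2CO2Me, 4 Å MS, THF, −20 °C → rt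
Reagents that add atoms: methyl bromoacetate (COC(=O)CBr)
Why: Fluoride-mediated regiospecific enolate alkylation, in which the ammonium enolate unmasked from the enol silane should be alkylated at the methyl-bearing α-carbon on the face anti to the bulky neighbouring C(CH3)2CO2Me group, which sets the quaternary centre with CH2CO2Me trans to that group.

**Step 3**
Reactants: 5 (R)-(−)-linalool
Product: 6 (R)-triethyl[(3,7-dimethylocta-1,6-dien-3-yl)oxy]silane
Conditions: TESOTf, 2,6-lutidine, CH2Cl2, −78 → 0 °C
Reagents that add atoms: triethylsilyl trifluoromethanesulfonate (CC[Si](CC)(CC)OS(=O)(=O)C(F)(F)F)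
Why: Silylation of a tertiary alcohol with a silyl triflate, which leaves the stereocentre untouched.

**Step 4**
Reactants: 6 (R)-triethyl[(3,7-dimethylocta-1,6-dien-3-yl)oxy]silane
Product: 8 (4R)-4-methyl-4-[(triethylsilyl)oxy]hex-5-enoic acid, via aldehyde 7 (not isolated)
Conditions: O3 (1.0 equiv, metered), MeCN/H2O 9:1, 0 °C; then aq NaClO2, 0 °C → rt
Reagents that add atoms: ozone ([O-][O+]=O); sodium chlorite ([Na+].[O-]Cl=O)
Why: Telescoped ozonolysis–chlorite (Pinnick-type) oxidation, in which ozone should cleave the electron-rich trisubstituted alkene much faster than the hindered vinyl group, the carbonyl oxide collapses to the aldehyde in aqueous acetonitrile, and chlorite oxidizes it to the acid in the same flask.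

**Step 5**
Reactants: 8 (4R)-4-methyl-4-[(triethylsilyl)oxy]hex-5-enoic acid
Product: 10 (3R)-triethyl[(5-iodo-3-methylpent-1-en-3-yl)oxy]silane, via Barton ester 9 (not isolated)
Conditions: N-hydroxypyridine-2-thione, DCC, DMAP (cat.), CH2Cl2, 0 °C, dark; then CHI3, PhH, hν (W lamp), rt
Reagents that add atoms: iodoform (IC(I)I)
Why: Barton decarboxylative iodination, in which the thiohydroxamate ester fragments to a primary radical that should abstract iodine from iodoform faster than it attacks the remote vinyl group (a 4-pentenyl radical does not cyclize), so the chain is shortened by one carbon without touching the stereocentre.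

**Step 6**
Reactants: 4 methyl 2-[(1R,2S)-2-(2-methoxy-2-oxoethyl)-2-methyl-3-oxocyclopentyl]-2-methylpropanoate; 10 (3R)-triethyl[(5-iodo-3-methylpent-1-en-3-yl)oxy]silane
Product: 14 methyl 2-[(1R,2S,3S)-2-(2-methoxy-2-oxoethyl)-2-methyl-3-[(3R)-3-methyl-3-[(triethylsilyl)oxy]pent-4-en-1-yl]-4-oxocyclohexyl]-2-methylpropanoate, via lithium alkoxide 11 (not isolated), via bromolithio carbenoid 12 (not isolated), via ring-enlarged lithium enolate 13 (not isolated)
Conditions: CH2Br2, LDA, THF, −95 °C, then 4; n-BuLi (1.1 equiv), −95 → −20 °C; DMPU, 10 (1.5 equiv), −40 °C → rt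
Reagents that add atoms: dibromomethane (BrCBr)
Why: LiCHBr2 should add to the cyclopentanone C=O far faster than to the two neopentyl-type methyl esters at −95 °C, and Br/Li exchange then gives a β-oxido carbenoid in which the alkoxide pushes a ring C–C bond onto the carbenoid carbon with loss of LiBr, so the five-membered ring becomes the six-membered ring and the lithium enolate lies only between the old carbonyl carbon and the inserted CH. The closest known reaction type is the Nozaki–Yamamoto β-oxido carbenoid ring enlargement of cycloalkanones with trapping of the ring-enlarged enolate. No ring is closed by cyclization, since the cyclohexane arises by 1,2-shift; the selectivity needed is migration of the quaternary α-carbon instead of the α-CH2, which the higher migratory aptitude of the more substituted carbon in this rearrangement should secure, with retention at the migrating carbon. The new stereocentre (the ring CH that carries the side chain) is set in the C-alkylation, where iodide 10 should approach the half-chair enolate axially on the face anti to the pseudoaxial methyl of the neighbouring quaternary carbon, placing the chain trans to that methyl and cis to CH2CO2Me. No base remains after the alkylation, so the kinetically formed axial epimer should not equilibrate.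

**Step 7**
Reactants: 14 methyl 2-[(1R,2S,3S)-2-(2-methoxy-2-oxoethyl)-2-methyl-3-[(3R)-3-methyl-3-[(triethylsilyl)oxy]pent-4-en-1-yl]-4-oxocyclohexyl]-2-methylpropanoate
Product: 15 methyl 2-[(1R,2R,3R)-2-(2-methoxy-2-oxoethyl)-2-methyl-4-methylidene-3-[(3R)-3-methyl-3-[(triethylsilyl)oxy]pent-4-en-1-yl]cyclohexyl]-2-methylpropanoate
Conditions: Zn, CH2Br2, TiCl4 (promoter), THF/CH2Cl2, 0 °C → rt (Takai–Lombardo)
Reagents that add atoms: dibromomethane (BrCBr)
Why: Takai–Lombardo methylenation, whose non-basic gem-dimetallic reagent should convert the hindered ketone into the exocyclic alkene without enolization (the α-stereocentre is kept; only its CIP descriptor changes) and without attacking the esters or the silyl ether.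

**Step 8**
Reactants: 15 methyl 2-[(1R,2R,3R)-2-(2-methoxy-2-oxoethyl)-2-methyl-4-methylidene-3-[(3R)-3-methyl-3-[(triethylsilyl)oxy]pent-4-en-1-yl]cyclohexyl]-2-methylpropanoate
Product: 16 methyl 2-[(1R,2R,3R)-3-[(3R)-3-hydroxy-3-methylpent-4-en-1-yl]-2-(2-methoxy-2-oxoethyl)-2-methyl-4-methylidenecyclohexyl]-2-methylpropanoate
Conditions: HF·pyridine, pyridine, THF, 0 °C → rt
Reagents that add atoms: none
Why: Fluoride cleavage of the triethylsilyl ether under buffered conditions that should neither ionize the tertiary allylic alcohol nor move the exocyclic double bond.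

**Step 9**
Reactants: 16 methyl 2-[(1R,2R,3R)-3-[(3R)-3-hydroxy-3-methylpent-4-en-1-yl]-2-(2-methoxy-2-oxoethyl)-2-methyl-4-methylidenecyclohexyl]-2-methylpropanoate
Product: 18 methyl 2-[(2R,4aS,5S,6R,8aR)-2-ethenyl-5-(2-methoxy-2-oxoethyl)-2,5,8a-trimethyloctahydro-2H-chromen-6-yl]-2-methylpropanoate, via organomercurial 17 (not isolated)
Conditions: Hg(OCOCF3)2, THF, −20 → 0 °C; then NaBH4, 3 M NaOH, 0 °C
Reagents that add atoms: none
Why: Intramolecular alkoxymercuration–demercuration, in which the tertiary hydroxyl on the axial side chain should add in the Markovnikov sense (6-exo) to the 1,1-disubstituted alkene and can reach the ring carbon only on its own face, giving the cis-fused ether with the new methyl axial (the O-bearing quaternary centre is relayed from the neighbouring CH) before borohydride replaces mercury by hydrogen.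

**Step 10**
Reactants: 18 methyl 2-[(2R,4aS,5S,6R,8aR)-2-ethenyl-5-(2-methoxy-2-oxoethyl)-2,5,8a-trimethyloctahydro-2H-chromen-6-yl]-2-methylpropanoate
Product: 20 2-[(2R,4aS,5S,6R,8aR)-5-(carboxymethyl)-2-ethenyl-2,5,8a-trimethyloctahydro-2H-chromen-6-yl]-2-methylpropanoic acid, via dipotassium salt 19 (not isolated)
Conditions: KOH (excess), ethylene glycol/H2O, 140 °C; then 1 M HCl to pH 3, 0 °C
Reagents that add atoms: potassium hydroxide ([K+].[OH-])
Why: Saponification of the two hindered methyl esters with hot hydroxide, to which the ether, the vinyl group and all stereocentres (none is an enolizable α-carbon) should be stable, followed by brief cold acidification to free the diacid.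

**Compound list**

1 | 2-methylcyclopent-2-en-1-one | CC1=CCCC1=O | starting material
2 | 1-methoxy-2-methyl-1-(trimethylsilyloxy)prop-1-ene | COC(O[Si](C)(C)C)=C(C)C | starting material
3 | methyl 2-methyl-2-[(1R)-2-methyl-3-(trimethylsilyloxy)cyclopent-2-en-1-yl]propanoate | C[Si](C)(C)OC1=C(C)[C@H](C(C)(C)C(=O)OC)CC1 | intermediate
4 | methyl 2-[(1R,2S)-2-(2-methoxy-2-oxoethyl)-2-methyl-3-oxocyclopentyl]-2-methylpropanoate | O=C1[C@@](C)(CC(=O)OC)[C@H](C(C)(C)C(=O)OC)CC1 | intermediate
5 | (R)-(−)-linalool | C=C[C@@](O)(C)CCC=C(C)C | starting material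
6 | (R)-triethyl[(3,7-dimethylocta-1,6-dien-3-yl)oxy]silane | C=C[C@@](O[Si](CC)(CC)CC)(C)CCC=C(C)C | intermediate
7 | (4R)-4-methyl-4-[(triethylsilyl)oxy]hex-5-enal (not isolated) | C=C[C@@](O[Si](CC)(CC)CC)(C)CCC=O | intermediate
8 | (4R)-4-methyl-4-[(triethylsilyl)oxy]hex-5-enoic acid | C=C[C@@](O[Si](CC)(CC)CC)(C)CCC(=O)O | intermediate
9 | 2-thioxopyridin-1(2H)-yl (4R)-4-methyl-4-[(triethylsilyl)oxy]hex-5-enoate (Barton ester, not isolated) | C=C[C@@](O[Si](CC)(CC)CC)(C)CCC(=O)On1ccccc1=S | intermediate
10 | (3R)-triethyl[(5-iodo-3-methylpent-1-en-3-yl)oxy]silane | C=C[C@@](O[Si](CC)(CC)CC)(C)CCI | intermediate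
11 | lithium alkoxide of methyl 2-[(1R,2S)-3-(dibromomethyl)-3-hydroxy-2-(2-methoxy-2-oxoethyl)-2-methylcyclopentyl]-2-methylpropanoate (either carbinol epimer; not isolated) | [Li]OC1(C(Br)Br)[C@@](C)(CC(=O)OC)[C@H](C(C)(C)C(=O)OC)CC1 | intermediate
12 | the corresponding β-oxido carbenoid, bromo(lithio)methyl in place of dibromomethyl (not isolated) | [Li]OC1(C([Li])Br)[C@@](C)(CC(=O)OC)[C@H](C(C)(C)C(=O)OC)CC1 | intermediate
13 | methyl 2-[(1R,2S)-4-(lithiooxy)-2-(2-methoxy-2-oxoethyl)-2-methylcyclohex-3-en-1-yl]-2-methylpropanoate (ring-enlarged enolate, not isolated) | [Li]OC1=C[C@@](C)(CC(=O)OC)[C@H](C(C)(C)C(=O)OC)CC1 | intermediate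
14 | methyl 2-[(1R,2S,3S)-2-(2-methoxy-2-oxoethyl)-2-methyl-3-[(3R)-3-methyl-3-[(triethylsilyl)oxy]pent-4-en-1-yl]-4-oxocyclohexyl]-2-methylpropanoate | C=C[C@@](O[Si](CC)(CC)CC)(C)CC[C@H]1[C@@](C)(CC(=O)OC)[C@H](C(C)(C)C(=O)OC)CCC1=O | intermediate
15 | methyl 2-[(1R,2R,3R)-2-(2-methoxy-2-oxoethyl)-2-methyl-4-methylidene-3-[(3R)-3-methyl-3-[(triethylsilyl)oxy]pent-4-en-1-yl]cyclohexyl]-2-methylpropanoate | C=C[C@@](O[Si](CC)(CC)CC)(C)CC[C@H]1[C@@](C)(CC(=O)OC)[C@H](C(C)(C)C(=O)OC)CCC1=C | intermediate
16 | methyl 2-[(1R,2R,3R)-3-[(3R)-3-hydroxy-3-methylpent-4-en-1-yl]-2-(2-methoxy-2-oxoethyl)-2-methyl-4-methylidenecyclohexyl]-2-methylpropanoate | C=C[C@@](O)(C)CC[C@H]1[C@@](C)(CC(=O)OC)[C@H](C(C)(C)C(=O)OC)CCC1=C | intermediate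
17 | organomercurial: compound 18 with CH2HgOCOCF3 in place of the 8a-methyl group (not isolated) | C=C[C@@]1(C)CC[C@H]2[C@@](C)(CC(=O)OC)[C@H](C(C)(C)C(=O)OC)CC[C@@]2(C[Hg]OC(=O)C(F)(F)F)O1 | intermediate
18 | methyl 2-[(2R,4aS,5S,6R,8aR)-2-ethenyl-5-(2-methoxy-2-oxoethyl)-2,5,8a-trimethyloctahydro-2H-chromen-6-yl]-2-methylpropanoate | C=C[C@@]1(C)CC[C@H]2[C@@](C)(CC(=O)OC)[C@H](C(C)(C)C(=O)OC)CC[C@@]2(C)O1 | intermediate
19 | dipotassium salt of 20 (not isolated) | C=C[C@@]1(C)CC[C@H]2[C@@](C)(CC(=O)[O-])[C@H](C(C)(C)C(=O)[O-])CC[C@@]2(C)O1.[K+].[K+] | intermediate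
20 | 2-[(2R,4aS,5S,6R,8aR)-5-(carboxymethyl)-2-ethenyl-2,5,8a-trimethyloctahydro-2H-chromen-6-yl]-2-methylpropanoic acid | C=C[C@@]1(C)CC[C@H]2[C@@](C)(CC(=O)O)[C@H](C(C)(C)C(=O)O)CC[C@@]2(C)O1 | target

**Step count and risks**

Total steps: 10. Longest linear sequence: 8 steps (from 5 through steps 3 to 10).

Steps most likely to fail:

1. Step 6. The SN2 capture of a hindered enolate by an unactivated primary iodide may be slow, which would allow proton exchange and with it loss of the regiochemical and configurational integrity at the α-carbon. Competing migration of the ring CH2 or attack of the organolithium reagents on an ester are further risks. Fallback, from 10 and 4, back to the route at 14: Kornblum oxidation of 10 (DMSO, NaHCO3) would give (3R)-3-methyl-3-[(triethylsilyl)oxy]pent-4-enal F1. Enolate 13, generated from 4 as in step 6, would add to F1 at −78 °C (aldol addition, a fast C–C bond formation on the same enolate face) to give the β-hydroxy ketone methyl 2-[(1R,2S,3R)-3-[(3R)-1-hydroxy-3-methyl-3-[(triethylsilyl)oxy]pent-4-en-1-yl]-2-(2-methoxy-2-oxoethyl)-2-methyl-4-oxocyclohexyl]-2-methylpropanoate F2. Thiocarbonyldiimidazole (DMAP) would convert it to the imidazolyl thiocarbonate of F2 F3, and Barton–McCombie reduction (Bu3SnH, AIBN, toluene, 80 °C) would return to 14.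

2. Step 1. Facial selectivity may be poor because the α-methyl enone binds the chiral Lewis acid less rigidly than the parent cycloalkenones for which this catalysis is established. Fallback, from commercial cyclopent-2-en-1-one and 2, back to the route at 3: the same catalytic Mukaiyama–Michael addition on the unsubstituted enone would give methyl 2-methyl-2-[(1R)-3-(trimethylsilyloxy)cyclopent-2-en-1-yl]propanoate F4. Fluoride-mediated methylation (BnMe3N+F−, MeI) would give the trans ketone methyl 2-methyl-2-[(1R,2S)-2-methyl-3-oxocyclopentyl]propanoate F5. Thermodynamic enol silylation (TMSCl, Et3N, DMF, 80 °C) toward the more substituted side would return to 3.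

3. Step 9. Ring closure to the congested cis-fused ether may be slow or reversible, and mercuration of the vinyl group may compete. Fallback, from 16, back to the route at 18: cobalt-salen-catalysed hydrogen-atom-transfer hydroalkoxylation (N-fluoro-2,4,6-trimethylpyridinium salt, silane), which converts the 1,1-disubstituted alkene into a tertiary radical/cation that the tethered hydroxyl traps irreversibly. This fallback makes no compound outside the list (F0).

**Further compounds**

F1 | step 6 | (3R)-3-methyl-3-[(triethylsilyl)oxy]pent-4-enal | C=C[C@@](O[Si](CC)(CC)CC)(C)CC=O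
F2 | step 6 | methyl 2-[(1R,2S,3R)-3-[(3R)-1-hydroxy-3-methyl-3-[(triethylsilyl)oxy]pent-4-en-1-yl]-2-(2-methoxy-2-oxoethyl)-2-methyl-4-oxocyclohexyl]-2-methylpropanoate | C=C[C@@](O[Si](CC)(CC)CC)(C)CC(O)[C@H]1[C@@](C)(CC(=O)OC)[C@H](C(C)(C)C(=O)OC)CCC1=O
F3 | step 6 | O-(1H-imidazol-1-ylcarbonothioyl) derivative of F2 | C=C[C@@](O[Si](CC)(CC)CC)(C)CC(OC(=S)n1ccnc1)[C@H]1[C@@](C)(CC(=O)OC)[C@H](C(C)(C)C(=O)OC)CCC1=O
F4 | step 1 | methyl 2-methyl-2-[(1R)-3-(trimethylsilyloxy)cyclopent-2-en-1-yl]propanoate | C[Si](C)(C)OC1=C[C@H](C(C)(C)C(=O)OC)CC1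
F5 | step 1 | methyl 2-methyl-2-[(1R,2S)-2-methyl-3-oxocyclopentyl]propanoate | O=C1[C@@H](C)[C@H](C(C)(C)C(=O)OC)CC1
F0 | step 9 | none | none
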